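## Analysis of the target

The target is an eremophilane sesquiterpenoid: a trans-fused decalin (ring A = C1–C5/C10, ring B = C5–C10) that carries a 2α-hydroxyl and a 4β-methyl on ring A, an angular 5β-methyl, and on ring B a 7β-isopropenyl, an 8α-hydroxyl and a 9α-(E)-3-methylpent-2-enoate. There are seven stereocentres (C2, C4, C5, C7, C8, C9, C10). In the chair–chair form the 5-methyl, 10-H, 2-OH, 7-isopropenyl and 8-OH are axial, while the 4-methyl and the 9-acyloxy group are equatorial. The core problem is the vicinal pair C4 (tertiary) and C5 (quaternary) with cis methyl groups, which cannot be corrected once the rings exist. The sensitive parts are the β,β-disubstituted (E)-enoate (geometry, deconjugation, addition of organometallics), the cis C8/C9 diol monoester (acyl migration) and the isopropenyl group (acid). Further difficulties are the distinction of three secondary hydroxyls, an axial isopropenyl group syn to the angular methyl, and a C9 oxygen that is γ to any ring A enone and therefore at risk in reductions. The route rests on ring A: the C2 oxygen sits para to C5, and C4/C5 carry cis methyls, which is the pattern of a Diels–Alder adduct of a 2-oxygenated diene (C3–C2–C1–C10) with (E)-2-methylbut-2-enal (C4, C5). In that adduct the formyl carbon is C6 and the diene substituent is C9, so both anchor points of ring B come with the cycloaddition.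

## Retrosynthetic reasoning

**C9–O acyl bond.** The enoate of 26 is removed last, giving triol 22 and acid chloride 24 (from acid 23). The ester cannot survive the organometallic and hydride steps, so it must come at the end. The forward step has to acylate only the equatorial 9α-hydroxyl; the tin acetal 25 of the only cis-vicinal diol does this without base.

**C7–C11 bond and C8–O.** Triol 22 is cut between C7 and the isopropenyl carbon, leading to the 7α,8α-epoxide 21. A trans-diaxial opening at C7 gives the 7β-isopropenyl/8α-hydroxyl pair in one operation. The epoxide comes from alkene 20, where the angular methyl and the 9α-hydroxyl both point a peracid to the α face.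

**C2 and C10 hydrogens.** The axial 2α-alcohol of 20 is traced to ketone 19 (equatorial hydride delivery). The 10α-hydrogen of 19 is traced to the C1=C10 enone 17, reduced by dissolving metal through 18. The reduction is placed on the bicyclic enone because only there does axial protonation of C10 give the trans ring fusion reliably. The C9 oxygen must be a free alcohol at that stage, held as its alkoxide, because an ether or ester γ to the enone would be expelled.

**Ring B (C7=C8) and the C8–C9 bond.** Ring B of 17 is opened at C7=C8 by a metathesis disconnection to diene 16. This alkene is exactly where the epoxide is needed later. The C8–C9 bond of 16 is then cut to aldehyde 15 and an (E)-alkenyl nucleophile carried on zinc. The quaternary C5 gives little facial bias at C9, so the carbinol is set by a chiral amino-alcohol catalyst. The extra carbons of the alkenyl group are lost again in the metathesis.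

**C6–C7 and oxidation-state changes.** Aldehyde 15 comes from alcohol 14 and PMB ether 13. The allyl group of 13 is cut at C6–C7: methylenation of aldehyde 12, which is the one-carbon homologue (via enol ether 11) of the neopentyl aldehyde 10. The formyl carbon of 10 thus becomes C6.

**C1=C10 unsaturation.** Enone 10 comes from silyl enol ether 9 by dehydrogenation. The enol ether fixes on which side of C2 the double bond appears, so this is done directly after the cycloaddition. It also removes the C10 centre, so its configuration in 9 is irrelevant.

**Ring A (C3–C4 and C5–C10).** Adduct 9 is cut into diene 7 and enal 8. This is the only disconnection that makes the quaternary C5, the C4 methyl and the C2 oxygen in one step from achiral partners, with the absolute configuration supplied by a catalyst.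

**Diene.** Diene 7 is the silyl dienol ether of enone 6, which is the Wittig product of aldehyde 4 and ylide 5. Aldehyde 4 comes from oxidative cleavage (through ozonide 3) of the symmetric bis-ether 2 of diol 1, so that both halves of 1 are used.

## Alternatives that were turned down

Alternative 1: oxidative radical bicyclisation of an acyclic β-keto ester.

The disconnection is at C1–C10 and C5–C6. The substrate would be the β-keto ester ethyl (6E)-8-(tert-butyldiphenylsilyloxy)-5,6-dimethyl-3-oxo-10-[(trimethylsilyl)methyl]undeca-6,10-dienoate A2. In the forward step Mn(OAc)3 with Cu(OAc)2 would oxidise A2 to a C1 radical. This adds to C10; the tertiary C5 radical then closes onto the allylsilane and gives ethyl 9α-(tert-butyldiphenylsilyloxy)-4β,5β-dimethyl-7-methylene-2-oxo-trans-decalin-1-carboxylate A1.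
- For it: both rings and the quaternary centre form in one step, and the 9α-oxygen is carried in from the start. On the C9 oxygen it is stronger than the chosen route, which has to set C9 by a separate catalyst-controlled addition.
- Against it: the C5 radical is planar, so the cis C4/C5 methyl relation depends on a weak preference in the second ring closure, a 6-endo attack of a hindered tertiary radical. A2 itself needs two stereocentres, a defined trisubstituted alkene and an allylsilane, all made beforehand. A1 then needs removal of the ester and conversion of an exocyclic C7 methylene into 7β-isopropenyl/8α-hydroxyl, for which the methylene offers no direct handle.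
- Comparison: the chosen route fixes C4/C5 by a concerted suprafacial addition, takes the absolute configuration from a catalyst, and ends with the alkene at C7=C8 where it is needed.

Alternative 2: conjugate methylation with enolate allylation in the same flask.

The disconnection is at C4–CH3 and C5–C6. The substrate would be the enone (S)-5-(tert-butyldimethylsilyloxy)-2-methylcyclohex-2-en-1-one A4. Me2CuLi would add its methyl group to C4 of A4, and the resulting C5 enolate would be allylated without isolation to give 2-allyl-2,3-dimethyl-5-(tert-butyldimethylsilyloxy)cyclohexanone A3, which is ring A with C6–C8 attached.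
- For it: it is short and uses well-known substrate control (anti addition to A4, then anti alkylation), and the 2α-oxygen is present from the beginning. On C2 it is stronger than the chosen route, which sets C2 late by a hydride reduction.
- Against it: no ring is closed. C10 of A3 is a hindered ketone to which C9 must still be attached, and C9 and C10 must then be set with no help from the key step. Allylation of a fully substituted enolate next to a tertiary centre is slow and open to enolate equilibration. The silyloxy group of A3 is β to the ketone and can be eliminated under the basic conditions. A4 must also be secured as a single enantiomer before the key step, since it is the only source of absolute configuration.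
- Comparison: the cycloaddition delivers the same C4/C5 array from achiral partners, together with C6 and C9 already attached at useful oxidation levels, which neither A4 nor A3 provides.

Alternative 3: type 2 carbonyl-ene closure of ring A.

The disconnection is at C1–C2. The substrate would be the aldehyde 3-(1-methyl-2-methylenecyclohexyl)butanal A6. Me2AlCl would promote the ene reaction of the formyl group of A6 with its exocyclic methylene to give 4β,5β-dimethyl-9(10)-octalin-2α-ol A5.
- For it: the ring closure and the axial 2α-hydroxyl are obtained in one step, and the alkene ends next to C9. On C2 this is stronger than the chosen route.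
- Against it: the difficult part, the C4/C5 pair, must already exist in A6, where C4 is a side-chain centre next to a quaternary carbon and has no obvious control. A5 has no functional group at C7 or C8, so the isopropenyl group, the 8α-hydroxyl and the 9α-oxygen would all have to be introduced on a nearly unfunctionalised ring B.
- Comparison: the chosen strategy spends one extra step on C2 but makes C4/C5 in its key step and leaves ring B with a handle on every carbon that needs one.

Key step: step 5

Convention: eremophilane numbering is used for all intermediates (C1–C10 ring carbons, methyls on C4 and C5, isopropenyl on C7); β is the face that carries the C5 methyl, α the opposite face.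

Assumption: the sense of induction of the two chiral catalysts (steps 5 and 12) is taken from the accepted transition-state models of these catalyst classes; both are available in either mirror-image form, so the other antipode would be used if the sense proved opposite.

## Route

Step 1
Reactants: 1 (Z)-but-2-ene-1,4-diol
Product: 2 (Z)-1,4-bis(4-methoxybenzyloxy)but-2-ene
Conditions: NaH (2.5 equiv), 4-methoxybenzyl chloride (2.2 equiv), Bu4NI (cat.), DMF, 0 °C → rt
Reagents that add atoms: 4-methoxybenzyl chloride COc1ccc(CCl)cc1
Why: Williamson etherification of both primary allylic hydroxyls; the symmetric bis-ether lets both halves of 1 end up in product after step 2.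

Step 2
Reactants: 2 (Z)-1,4-bis(4-methoxybenzyloxy)but-2-ene
Product: 4 2-(4-methoxybenzyloxy)acetaldehyde, via secondary ozonide 3 (not isolated)
Conditions: O3, CH2Cl2, −78 °C (Sudan Red end point); PPh3, −78 °C → rt
Reagents that add atoms: ozone [O-][O+]=O
Why: Ozonolysis with reductive work-up; the electron-rich cis alkene reacts before the anisyl rings when ozone is stopped at the indicator end point, and each molecule of 2 gives two of 4.

Step 3
Reactants: 4 2-(4-methoxybenzyloxy)acetaldehyde; 5 1-(triphenylphosphoranylidene)propan-2-one
Product: 6 (E)-5-(4-methoxybenzyloxy)pent-3-en-2-one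
Conditions: CH2Cl2, rt → 40 °C
Reagents that add atoms: none
Why: Wittig olefination with a stabilised ylide, which should give the (E)-enone.

Step 4
Reactants: 6 (E)-5-(4-methoxybenzyloxy)pent-3-en-2-one
Product: 7 (E)-2-(tert-butyldimethylsilyloxy)-5-(4-methoxybenzyloxy)penta-1,3-diene
Conditions: tert-butyldimethylsilyl triflate, Et3N, CH2Cl2, 0 °C
Reagents that add atoms: tert-butyldimethylsilyl trifluoromethanesulfonate CC(C)(C)[Si](C)(C)OS(=O)(=O)C(F)(F)F
Why: Soft enolisation (silyl triflate and amine) of the methyl ketone at the methyl group gives the cross-conjugated 2-silyloxydiene; the (E) alkene is untouched.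

Step 5
Reactants: 7 (E)-2-(tert-butyldimethylsilyloxy)-5-(4-methoxybenzyloxy)penta-1,3-diene; 8 (E)-2-methylbut-2-enal
Product: 9 4-(tert-butyldimethylsilyloxy)-2-[(4-methoxybenzyloxy)methyl]-1,6-dimethylcyclohex-3-ene-1-carbaldehyde (methyls cis and β; formyl α; C10 side chain drawn cis to formyl)
Conditions: 8 (2 equiv), oxazaborolidinium bis(trifluoromethanesulfonyl)imide catalyst [from (R)-α,α-diphenylprolinol, (2-MeC6H4BO)3 and (CF3SO2)2NH; 20 mol%], CH2Cl2, −78 → −40 °C; Et3N quench
Reagents that add atoms: none
Why: The N-protonated oxazaborolidine is a strong chiral Lewis acid that binds the formyl oxygen of 8 at boron while the formyl C–H is held by the ring oxygen, so the s-trans enal lies over one aryl group and only one face stays open. Diene 7 then adds in a concerted, asynchronous [4+2] cycloaddition in which its CH2 terminus (C3) bonds to the β-carbon (C4) ahead of the bond between the substituted terminus (C10) and the α-carbon (C5); the closest known reaction type is the oxazaborolidinium-catalysed Diels–Alder reaction of α-substituted enals with 2-silyloxy-1,3-dienes. Ring A closes as a six-membered ring in this single intermolecular suprafacial cycloaddition, which forms C3–C4 and C5–C10 and leaves C2 as a regiodefined silyl enol ether. The cis relation of the C4 and C5 methyls follows from the (E) geometry of 8, and their absolute configuration from the enal face left open by the catalyst. C10 is set by the endo/exo preference (the formyl-cis isomer is drawn) but becomes trigonal in step 6, so it need not be controlled. The step needs one regiochemistry and one enal face: the 2-silyloxy and 1-alkyl groups of 7 both raise the frontier-orbital coefficient at C3, which pairs with the electrophilic β-carbon of the bound enal, and the catalyst supplies the face. Low temperature and excess 8 limit Mukaiyama-type desilylation of 7.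

Step 6
Reactants: 9 4-(tert-butyldimethylsilyloxy)-2-[(4-methoxybenzyloxy)methyl]-1,6-dimethylcyclohex-3-ene-1-carbaldehyde
Product: 10 2-[(4-methoxybenzyloxy)methyl]-1,6-dimethyl-4-oxocyclohex-2-ene-1-carbaldehyde (methyls cis and β; formyl α)
Conditions: Pd(OAc)2 (1.05 equiv), MeCN, rt → 40 °C
Reagents that add atoms: none
Why: Saegusa–Ito oxidation: silicon-to-palladium exchange gives a palladium enolate at C1–C2, and β-hydride loss from C10, the only β-hydrogen, gives the C1=C10 enone with the regiochemistry fixed by the enol ether; both C10 epimers of 9 converge.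

Step 7
Reactants: 10 2-[(4-methoxybenzyloxy)methyl]-1,6-dimethyl-4-oxocyclohex-2-ene-1-carbaldehyde
Product: 11 3-[(4-methoxybenzyloxy)methyl]-4-(2-methoxyvinyl)-4,5-dimethylcyclohex-2-en-1-one (E/Z mixture at the enol ether; methyls cis and β)
Conditions: (methoxymethyl)triphenylphosphonium chloride (1.3 equiv), KN(SiMe3)2 (1.25 equiv), THF, 0 °C; then 10, −78 → 0 °C
Reagents that add atoms: (methoxymethyl)triphenylphosphonium chloride COC[P+](c1ccccc1)(c1ccccc1)c1ccccc1.[Cl-]
Why: Wittig reaction of an alkoxy ylide; an aldehyde reacts far faster than the carbonyl of a β,β-disubstituted cyclohexenone, so a small excess at low temperature should take the formyl group only, and the enol ether geometry is of no consequence.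

Step 8
Reactants: 11 3-[(4-methoxybenzyloxy)methyl]-4-(2-methoxyvinyl)-4,5-dimethylcyclohex-2-en-1-one
Product: 12 2-[2-[(4-methoxybenzyloxy)methyl]-1,6-dimethyl-4-oxocyclohex-2-en-1-yl]acetaldehyde (methyls cis and β)
Conditions: 2 M aq. HCl, THF, rt
Reagents that add atoms: water O
Why: Acid hydrolysis of the enol ether (C-protonation, then collapse of the hemiacetal) gives the homologated aldehyde; the enone and the PMB ether tolerate dilute aqueous acid at room temperature.

Step 9
Reactants: 12 2-[2-[(4-methoxybenzyloxy)methyl]-1,6-dimethyl-4-oxocyclohex-2-en-1-yl]acetaldehyde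
Product: 13 4-allyl-3-[(4-methoxybenzyloxy)methyl]-4,5-dimethylcyclohex-2-en-1-one (methyls cis and β; allyl α)
Conditions: methyltriphenylphosphonium bromide (1.2 equiv), KN(SiMe3)2 (1.15 equiv), THF, 0 °C; then 12, −78 → 0 °C
Reagents that add atoms: methyltriphenylphosphonium bromide C[P+](c1ccccc1)(c1ccccc1)c1ccccc1.[Br-]
Why: Wittig methylenation, again selective for the aldehyde over the conjugated ketone at low temperature; it completes the C6–C7 allyl arm.

Step 10
Reactants: 13 4-allyl-3-[(4-methoxybenzyloxy)methyl]-4,5-dimethylcyclohex-2-en-1-one
Product: 14 4-allyl-3-(hydroxymethyl)-4,5-dimethylcyclohex-2-en-1-one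
Conditions: DDQ (1.3 equiv), CH2Cl2/pH 7 buffer (10:1), 0 °C → rt
Reagents that add atoms: none
Why: Oxidative PMB cleavage (hydride abstraction at the anisylic carbon, then hydrolysis of the oxocarbenium ion); the electron-poor enone and the terminal alkene are not attacked.

Step 11
Reactants: 14 4-allyl-3-(hydroxymethyl)-4,5-dimethylcyclohex-2-en-1-one
Product: 15 6-allyl-5,6-dimethyl-3-oxocyclohex-1-ene-1-carbaldehyde (methyls cis and β; allyl α)
Conditions: Dess–Martin periodinane, CH2Cl2, 0 °C → rt; used directly
Reagents that add atoms: none
Why: Dess–Martin oxidation of the primary allylic alcohol under neutral conditions, without over-oxidation or movement of the enone.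

Step 12
Reactants: 15 6-allyl-5,6-dimethyl-3-oxocyclohex-1-ene-1-carbaldehyde
Product: 16 4-allyl-3-[(1R,2E)-1-hydroxyhept-2-en-1-yl]-4,5-dimethylcyclohex-2-en-1-one (methyls cis and β; allyl α)
Conditions: hex-1-yne, (c-C6H11)2BH, toluene, 0 °C → rt; Et2Zn, −78 °C; (+)-3-exo-morpholinoisoborneol (5 mol%); then 15, −20 → 0 °C; aq. NH4Cl
Reagents that add atoms: hex-1-yne CCCCC#C
Why: Hydroboration, boron-to-zinc exchange and amino-alcohol-catalysed 1,2-addition of the (E)-alkenylzinc to the aldehyde; the ligand-bound zinc complex should deliver the alkenyl group to the Re face of C9, which sets the (R)-carbinol (9α-oxygen after ring closure) under reagent control. Organozinc reagents add neither to the enone carbonyl nor in conjugate fashion under these conditions, and the butyl terminus is lost in step 13.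

Step 13
Reactants: 16 4-allyl-3-[(1R,2E)-1-hydroxyhept-2-en-1-yl]-4,5-dimethylcyclohex-2-en-1-one
Product: 17 9α-hydroxy-11,12,13-trinoreremophila-1(10),7-dien-2-one
Conditions: second-generation Grubbs catalyst (H2IMes)(PCy3)Cl2Ru=CHPh (5 mol%), CH2Cl2, 40 °C
Reagents that add atoms: none
Why: Ring-closing metathesis: the ruthenium carbene loads on the terminal allyl alkene, closes onto the disubstituted alkene and forms the six-membered ring B with C7=C8, expelling hex-1-ene; the electron-poor trisubstituted C1=C10 alkene does not take part.

Step 14
Reactants: 17 9α-hydroxy-11,12,13-trinoreremophila-1(10),7-dien-2-one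
Product: 19 9α-hydroxy-11,12,13-trinor-10α-eremophil-7-en-2-one, via dilithium enolate-alkoxide 18 (not isolated)
Conditions: LiN(SiMe3)2 (1.0 equiv), THF, −78 °C; Li (5 equiv), NH3(l)/THF, −78 °C; isoprene; solid NH4Cl
Reagents that add atoms: none
Why: Dissolving-metal (Birch-type) reduction of the enone: the C10 carbanion is protonated axially from the α face, as in the classical reduction of angular-methyl octalones, which gives the trans ring fusion (10α-H). The C9 oxygen is held as its lithium alkoxide, which is not a leaving group, so β-elimination from C10 is suppressed; the ketone stays masked as enolate 18 until the quench and the isolated C7=C8 alkene is inert.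

Step 15
Reactants: 19 9α-hydroxy-11,12,13-trinor-10α-eremophil-7-en-2-one
Product: 20 11,12,13-trinor-10α-eremophil-7-ene-2α,9α-diol
Conditions: LiBH(s-Bu)3 (2.5 equiv), THF, −78 °C; aq. NH4Cl
Reagents that add atoms: none
Why: The bulky trialkylborohydride attacks the C2 ketone along the equatorial path, because axial approach is hindered by the axial hydrogens at C4 and C10, and so gives the axial 2α-alcohol.

Step 16
Reactants: 20 11,12,13-trinor-10α-eremophil-7-ene-2α,9α-diol
Product: 21 7α,8α-epoxy-11,12,13-trinor-10α-eremophilane-2α,9α-diol
Conditions: mCPBA (1.2 equiv), NaHCO3, CH2Cl2, 0 °C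
Reagents that add atoms: 3-chloroperbenzoic acid O=C(OO)c1cccc(Cl)c1
Why: Prilezhaev epoxidation; the β face of C7=C8 is screened by the axial C5 methyl and the allylic 9α-hydroxyl hydrogen-bonds the peracid on the α face (Henbest effect), so both effects favour the 7α,8α-epoxide.

Step 17
Reactants: 21 7α,8α-epoxy-11,12,13-trinor-10α-eremophilane-2α,9α-diol
Product: 22 10α-eremophil-11-ene-2α,8α,9α-triol (7β-isopropenyl)
Conditions: isopropenylmagnesium bromide (6 equiv), CuI (0.5 equiv), THF, −30 → 0 °C; aq. NH4Cl
Reagents that add atoms: isopropenylmagnesium bromide C=C(C)[Mg]Br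
Why: Copper-catalysed Grignard opening of the epoxide with inversion; by the Fürst–Plattner rule the trans-diaxial path requires attack at C7 from the β face, giving the 7β-isopropenyl group and the axial 8α-hydroxyl. Attack at C8 would need a twist-boat and is next to the C9 alkoxide, and the cis epoxy alcohol cannot undergo Payne rearrangement.

Step 18
Reactants: 23 (E)-3-methylpent-2-enoic acid
Product: 24 (E)-3-methylpent-2-enoyl chloride
Conditions: (COCl)2 (1.2 equiv), DMF (cat.), CH2Cl2, 0 °C → rt; evaporate
Reagents that add atoms: oxalyl chloride O=C(Cl)C(=O)Cl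
Why: Acid chloride formation through the Vilsmeier-type chloroiminium species without amine base, which keeps the (E) geometry and the conjugation of the acyl group.

Step 19
Reactants: 22 10α-eremophil-11-ene-2α,8α,9α-triol; 24 (E)-3-methylpent-2-enoyl chloride
Product: 26 9α-[(E)-3-methylpent-2-enoyloxy]-10α-eremophil-11-ene-2α,8α-diol, via dibutylstannylene acetal 25 (not isolated)
Conditions: Bu2SnO (1.05 equiv), toluene, reflux (removal of water); then 24 (1.05 equiv), toluene, 0 °C → rt
Reagents that add atoms: none
Why: Regioselective stannylene-mediated acylation: the tin acetal forms on the only cis-vicinal diol (C8/C9) and activates its equatorial oxygen (C9), which is acylated without added base, while the axial 2- and 8-hydroxyls stay free. Base-free conditions avoid E/Z scrambling of the acyl group and acyl migration.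

## Compound list

1 | (Z)-but-2-ene-1,4-diol | OC/C=C\CO | starting material
2 | (Z)-1,4-bis(4-methoxybenzyloxy)but-2-ene | COc1ccc(COC/C=C\COCc2ccc(OC)cc2)cc1 | intermediate
3 | 3,5-bis[(4-methoxybenzyloxy)methyl]-1,2,4-trioxolane (secondary ozonide) | COc1ccc(COCC2OOC(COCc3ccc(OC)cc3)O2)cc1 | intermediate (not isolated)
4 | 2-(4-methoxybenzyloxy)acetaldehyde | COc1ccc(COCC=O)cc1 | intermediate
5 | 1-(triphenylphosphoranylidene)propan-2-one | CC(=O)C=P(c1ccccc1)(c1ccccc1)c1ccccc1 | starting material
6 | (E)-5-(4-methoxybenzyloxy)pent-3-en-2-one | CC(=O)/C=C/COCc1ccc(OC)cc1 | intermediate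
7 | (E)-2-(tert-butyldimethylsilyloxy)-5-(4-methoxybenzyloxy)penta-1,3-diene | C=C(O[Si](C)(C)C(C)(C)C)/C=C/COCc1ccc(OC)cc1 | intermediate
8 | (E)-2-methylbut-2-enal | C/C=C(\C)C=O | starting material
9 | 4-(tert-butyldimethylsilyloxy)-2-[(4-methoxybenzyloxy)methyl]-1,6-dimethylcyclohex-3-ene-1-carbaldehyde (methyls cis, formyl trans to them, side chain cis to formyl) | O=C[C@]1(C)[C@@H](C)CC(O[Si](C)(C)C(C)(C)C)=C[C@@H]1COCc1ccc(OC)cc1 | intermediate
10 | 2-[(4-methoxybenzyloxy)methyl]-1,6-dimethyl-4-oxocyclohex-2-ene-1-carbaldehyde (methyls cis) | O=C[C@]1(C)[C@@H](C)CC(=O)C=C1COCc1ccc(OC)cc1 | intermediate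
11 | 3-[(4-methoxybenzyloxy)methyl]-4-(2-methoxyvinyl)-4,5-dimethylcyclohex-2-en-1-one (E/Z mixture, methyls cis) | COC=C[C@]1(C)[C@@H](C)CC(=O)C=C1COCc1ccc(OC)cc1 | intermediate
12 | 2-[2-[(4-methoxybenzyloxy)methyl]-1,6-dimethyl-4-oxocyclohex-2-en-1-yl]acetaldehyde (methyls cis) | O=CC[C@]1(C)[C@@H](C)CC(=O)C=C1COCc1ccc(OC)cc1 | intermediate
13 | 4-allyl-3-[(4-methoxybenzyloxy)methyl]-4,5-dimethylcyclohex-2-en-1-one (methyls cis) | C=CC[C@]1(C)[C@@H](C)CC(=O)C=C1COCc1ccc(OC)cc1 | intermediate
14 | 4-allyl-3-(hydroxymethyl)-4,5-dimethylcyclohex-2-en-1-one (methyls cis) | C=CC[C@]1(C)[C@@H](C)CC(=O)C=C1CO | intermediate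
15 | 6-allyl-5,6-dimethyl-3-oxocyclohex-1-ene-1-carbaldehyde (methyls cis) | C=CC[C@]1(C)[C@@H](C)CC(=O)C=C1C=O | intermediate
16 | 4-allyl-3-[(1R,2E)-1-hydroxyhept-2-en-1-yl]-4,5-dimethylcyclohex-2-en-1-one (methyls cis) | C=CC[C@]1(C)[C@@H](C)CC(=O)C=C1[C@H](O)/C=C/CCCC | intermediate
17 | 9α-hydroxy-11,12,13-trinoreremophila-1(10),7-dien-2-one | O=C1C=C2[C@H](O)C=CC[C@]2(C)[C@@H](C)C1 | intermediate
18 | dilithium 2-enolate 9-alkoxide of 19 | [Li]OC1=C[C@H]2[C@H](O[Li])C=CC[C@]2(C)[C@@H](C)C1 | intermediate (not isolated)
19 | 9α-hydroxy-11,12,13-trinor-10α-eremophil-7-en-2-one | O=C1C[C@H]2[C@H](O)C=CC[C@]2(C)[C@@H](C)C1 | intermediate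
20 | 11,12,13-trinor-10α-eremophil-7-ene-2α,9α-diol | O[C@@H]1C[C@H]2[C@H](O)C=CC[C@]2(C)[C@@H](C)C1 | intermediate
21 | 7α,8α-epoxy-11,12,13-trinor-10α-eremophilane-2α,9α-diol | O[C@@H]1C[C@H]2[C@H](O)[C@@H]3O[C@@H]3C[C@]2(C)[C@@H](C)C1 | intermediate
22 | 10α-eremophil-11-ene-2α,8α,9α-triol | C=C(C)[C@H]1C[C@]2(C)[C@@H](C)C[C@H](O)C[C@H]2[C@H](O)[C@@H]1O | intermediate
23 | (E)-3-methylpent-2-enoic acid | CC/C(C)=C/C(=O)O | starting material
24 | (E)-3-methylpent-2-enoyl chloride | CC/C(C)=C/C(Cl)=O | intermediate
25 | 8α,9α-O-dibutylstannylene acetal of 22 | C=C(C)[C@H]1C[C@]2(C)[C@@H](C)C[C@H](O)C[C@H]2[C@@H]3O[Sn](CCCC)(CCCC)O[C@H]13 | intermediate (not isolated)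
26 | 9α-[(E)-3-methylpent-2-enoyloxy]-10α-eremophil-11-ene-2α,8α-diol | C=C(C)[C@H]1C[C@]2(C)[C@@H](C)C[C@H](O)C[C@H]2[C@H](OC(=O)/C=C(\C)CC)[C@@H]1O | target

## Step count and least certain steps

Total: 19 steps. Longest linear sequence: 18 steps (steps 1–17 and 19); step 18 is a one-step side branch.

**Step 5 (key step).** The enal is both α-branched and β-substituted, so the cycloaddition may be slow. Slow addition gives the cationic catalyst time to desilylate or oligomerise the diene, and shielding of the enal face may be incomplete. Fallback, from 7 and 8, returning at 16: the cycloaddition is run with Me2AlCl in CH2Cl2 at −78 °C to give racemic 9, that is 9 together with its mirror image F1. Steps 6–11 are carried out on the racemate, which gives 10–15 together with the mirror image of 10 F2, the mirror image of 11 F3, the mirror image of 12 F4, the mirror image of 13 F5, the mirror image of 14 F6 and the mirror image of 15 F7. The catalyst-controlled addition of step 12 then turns 15 into 16 and F7 into the diastereomeric (R)-carbinol F8; these are diastereomers and are separated by chromatography, so that step 12 serves as the resolution.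

**Step 12.** The aldehyde is strongly electrophilic (its alkene is also conjugated to the ring ketone), so uncatalysed background addition may erode the facial control, and ethyl transfer from zinc may compete. Fallback, from 15, returning at 17: vinylmagnesium bromide with CeCl3 in THF at −78 °C adds to the aldehyde without stereocontrol and gives the (R)-vinyl carbinol F9 and its (S)-epimer F10, which are separated. F10 is inverted by a Mitsunobu reaction (4-nitrobenzoic acid, PPh3, diisopropyl azodicarboxylate) to the 4-nitrobenzoate F11, whose methanolysis (K2CO3, MeOH) gives more F9. Ring-closing metathesis of F9 with the second-generation Grubbs catalyst gives 17.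

**Step 14.** The C10 carbanion may expel the C9 oxygen if the alkoxide is not fully formed, the γ-hydroxy enone may isomerise to a 1,4-diketone under base, and the ketone may be over-reduced. Fallback, from 17, returning at 21: the isolated C7=C8 alkene of 17 is epoxidised first with mCPBA to the 7α,8α-epoxy enone F12. The C1=C10 alkene is then hydrogenated with [Ir(cod)(PCy3)(py)]PF6 and H2 in CH2Cl2, where the 9α-hydroxyl directs hydrogen to the α face and gives the trans-fused epoxy ketone F13. Reduction of F13 with LiBH(s-Bu)3 gives 21.

**Step 17.** The axial approach to C7 is syn to the angular methyl, so the opening may be slow. That would leave room for bromohydrin formation by magnesium bromide, for attack at C8, or for base-induced isomerisation of the epoxide to an allylic alcohol. Fallback, from 21, returning at 22: the epoxide is opened with the slimmer nucleophile lithium acetylide–ethylenediamine in DMSO, which gives the 7β-ethynyl triol F14 by the same trans-diaxial path. Zirconium-catalysed carboalumination of the alkyne (Me3Al, Cp2ZrCl2, CH2Cl2) followed by protonolysis turns the ethynyl group into isopropenyl and gives 22.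

**Step 19.** Acylation may take place at the wrong hydroxyl, the acyl group may migrate between the cis C8 and C9 oxygens, or the enoyl group may isomerise. Fallback, from 22, returning at 26: the cis diol is protected as the 8α,9α-acetonide F15 (2,2-dimethoxypropane, pyridinium 4-toluenesulfonate). The 2α-hydroxyl is silylated to the silyl ether F16 (tert-butyldimethylsilyl triflate, 2,6-lutidine), and the acetonide is removed with aqueous acetic acid to give the 2-silyl-protected diol F17. The equatorial 9α-hydroxyl is acylated with 24 and pyridine at −20 °C to the ester F18, and the silyl group is removed with HF·pyridine to give 26.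

## Further compounds

F1 | step 5 | mirror image of 9 | O=C[C@@]1(C)[C@H](C)CC(O[Si](C)(C)C(C)(C)C)=C[C@H]1COCc1ccc(OC)cc1
F2 | step 5 | mirror image of 10 | O=C[C@@]1(C)[C@H](C)CC(=O)C=C1COCc1ccc(OC)cc1
F3 | step 5 | mirror image of 11 | COC=C[C@@]1(C)[C@H](C)CC(=O)C=C1COCc1ccc(OC)cc1
F4 | step 5 | mirror image of 12 | O=CC[C@@]1(C)[C@H](C)CC(=O)C=C1COCc1ccc(OC)cc1
F5 | step 5 | mirror image of 13 | C=CC[C@@]1(C)[C@H](C)CC(=O)C=C1COCc1ccc(OC)cc1
F6 | step 5 | mirror image of 14 | C=CC[C@@]1(C)[C@H](C)CC(=O)C=C1CO
F7 | step 5 | mirror image of 15 | C=CC[C@@]1(C)[C@H](C)CC(=O)C=C1C=O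
F8 | step 5 | (R)-carbinol in the mirror-image ring series (diastereomer of 16) | C=CC[C@@]1(C)[C@H](C)CC(=O)C=C1[C@H](O)/C=C/CCCC
F9 | step 12 | 4-allyl-3-[(1R)-1-hydroxyprop-2-en-1-yl]-4,5-dimethylcyclohex-2-en-1-one | C=CC[C@]1(C)[C@@H](C)CC(=O)C=C1[C@H](O)C=C
F10 | step 12 | 4-allyl-3-[(1S)-1-hydroxyprop-2-en-1-yl]-4,5-dimethylcyclohex-2-en-1-one | C=CC[C@]1(C)[C@@H](C)CC(=O)C=C1[C@@H](O)C=C
F11 | step 12 | 4-nitrobenzoate of F9 | C=CC[C@]1(C)[C@@H](C)CC(=O)C=C1[C@H](OC(=O)c1ccc(cc1)[N+](=O)[O-])C=C
F12 | step 14 | 7α,8α-epoxy-9α-hydroxy-11,12,13-trinoreremophil-1(10)-en-2-one | O=C1C=C2[C@H](O)[C@@H]3O[C@@H]3C[C@]2(C)[C@@H](C)C1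
F13 | step 14 | 7α,8α-epoxy-9α-hydroxy-11,12,13-trinor-10α-eremophilan-2-one | O=C1C[C@H]2[C@H](O)[C@@H]3O[C@@H]3C[C@]2(C)[C@@H](C)C1
F14 | step 17 | 7β-ethynyl-11,12,13-trinor-10α-eremophilane-2α,8α,9α-triol | C#C[C@H]1C[C@]2(C)[C@@H](C)C[C@H](O)C[C@H]2[C@H](O)[C@@H]1O
F15 | step 19 | 8α,9α-acetonide of 22 | C=C(C)[C@H]1C[C@]2(C)[C@@H](C)C[C@H](O)C[C@H]2[C@@H]3OC(C)(C)O[C@H]13
F16 | step 19 | 2α-tert-butyldimethylsilyl ether of F15 | C=C(C)[C@H]1C[C@]2(C)[C@@H](C)C[C@H](O[Si](C)(C)C(C)(C)C)C[C@H]2[C@@H]3OC(C)(C)O[C@H]13
F17 | step 19 | 2α-(tert-butyldimethylsilyloxy)-10α-eremophil-11-ene-8α,9α-diol | C=C(C)[C@H]1C[C@]2(C)[C@@H](C)C[C@H](O[Si](C)(C)C(C)(C)C)C[C@H]2[C@H](O)[C@@H]1O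
F18 | step 19 | 2α-tert-butyldimethylsilyl ether of 26 | C=C(C)[C@H]1C[C@]2(C)[C@@H](C)C[C@H](O[Si](C)(C)C(C)(C)C)C[C@H]2[C@H](OC(=O)/C=C(\C)CC)[C@@H]1O
A1 | alternative 1 | ethyl 9α-(tert-butyldiphenylsilyloxy)-4β,5β-dimethyl-7-methylene-2-oxo-trans-decalin-1-carboxylate | C=C1C[C@]2(C)[C@@H](C)CC(=O)[C@H](C(=O)OCC)[C@H]2[C@H](O[Si](c3ccccc3)(c3ccccc3)C(C)(C)C)C1
A2 | alternative 1 | ethyl (6E)-8-(tert-butyldiphenylsilyloxy)-5,6-dimethyl-3-oxo-10-[(trimethylsilyl)methyl]undeca-6,10-dienoate | CCOC(=O)CC(=O)C[C@H](C)/C(C)=C/[C@H](O[Si](c1ccccc1)(c1ccccc1)C(C)(C)C)CC(=C)C[Si](C)(C)C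
A3 | alternative 2 | 2-allyl-2,3-dimethyl-5-(tert-butyldimethylsilyloxy)cyclohexanone | C=CC[C@]1(C)[C@@H](C)C[C@H](O[Si](C)(C)C(C)(C)C)CC1=O
A4 | alternative 2 | (S)-5-(tert-butyldimethylsilyloxy)-2-methylcyclohex-2-en-1-one | CC1=CC[C@H](O[Si](C)(C)C(C)(C)C)CC1=O
A5 | alternative 3 | 4β,5β-dimethyl-9(10)-octalin-2α-ol | C1C[C@]2(C)[C@@H](C)C[C@H](O)CC2=CC1
A6 | alternative 3 | 3-(1-methyl-2-methylenecyclohexyl)butanal | C=C1CCCC[C@]1(C)[C@@H](C)CC=O
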